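The data are simulated on assumed constants; noise was put on by code.

Time separates the two runs I had: Wednesday's flask was read up to 50.0 s, Friday's from 10.0 min to 40.0 min, and their charges differ in cL, 0.20 M against 0.10 M.

all flasks: D 0.10 M
- Friday's: Q 0.090 M; L 0.10 M; the very flask that is asked about, followed so far
- Wednesday's: Q 0.090 M; L 0.20 M; run made earlier
- flask: Q 0.0900 M; L 0.100 M; time 40 min

Friday's run (percent of the D charged)

| time / min | J / % | D / % |
|---|---|---|
| 10.0 | 57.9 | 0 |
| 20.0 | 57.7 | 0 |
| 30.0 | 58.5 | 0 |
| 40.0 | 58.2 | 0.1 |

Wednesday's run (percent of the D charged)

| time / s | J / % | D / % |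
|---|---|---|
| 10.0 | 0.3 | 93.4 |
| 20.0 | 0 | 87.0 |
| 50.0 | 4.1 | 70.1 |

(scatter of a reading: 0.3 percentage points)

- south-west: change nothing and wait 12 min more
- west: at 40 min add Q, 50.0% of the amount charged, then wait 12 min
- south: at 40 min take out 90% of the J then present, then wait 12 min

- as a solid, counted per litre of solution: D
- removed J is counted in
- steps that have been proposed: G -> E; D <-> G; Q + E -> J; E + L -> Z
- at the start none of D is in solution
- additions bring no volume worth counting

- J, in percent of the D first charged, at 40 min
- which option adds most J ("none" when 2 percentage points or less is all one gets) (south-west / west / south / none)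
- J present, with what was taken out counted in, in percent of the D first charged, after south-west
- J present, with what was taken out counted in, in percent of the D first charged, after south

Wednesday's D readings gave me a loss constant of 0.426 min⁻¹ and a half-life of 1.63 min. Wednesday's run ended with 70.1% of D because it was stopped sooner than one such half-life. Friday's flask showed 0% of D at its first reading, at 10.0 min, and its J then stayed flat, with a mean of 58.1%.

I took Friday's flat J to mean that E was no longer being made, so the remaining D had gone to Z. Dividing the rate of Q + E → J by that of E + L → Z drops time and cE, leaving a ratio proportional to cQ/cL. The proportionality constant, s, is the selectivity factor, and integrating shows that the fraction of Q left equals the fraction of L left raised to the power s. Friday's balance left 0.0319 M of Q and 0.0581 M of L, so Q was not the limiting reagent, and s = 1.91. The starting rate ratio was therefore 1.72 in Friday's flask and 0.858 in Wednesday's. I committed to the mean for J and expected no gain from any option.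

The forecast gave 58.1%, best none, 58.1% after south-west and 58.1% after south, holding that “The flask has therefore finished”.

The flask gave 58.1%, best none, 58.1% after south-west and 58.1% after south.

    G → E (k = 0.0170 s⁻¹)
    D ⇌ G, rate k2*(cs2 - [G]) while solid is left; crystals form when [G] > cs2 (solubility = 0.0770 M, k = 0.00930 s⁻¹)
    Q + E → J (k = 0.840 M⁻¹ s⁻¹)
    E + L → Z (k = 0.440 M⁻¹ s⁻¹)

At the charges of this flask, E's half-life was 0.15 min by the step to J and 0.26 min by the step to Z, a ratio of 1.73, and s·cQ/cL from the charges is 1.72. The neighbour flask charged with 0.022 M of Q ended with J at 20.9% and L at 21% of its charge, so s puts its remaining Q at 5.08% of its charge, and it held 5.0%.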